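**Retrosynthetic overview**

1. Both halves of the target are the same flavan-3,4-diol (2R,3R,4S; 2,3-cis-3,4-trans). The C4(upper)–O–C3(lower) ether is therefore cut last (oxidative etherification, step 8), giving two derivatives, 11 and 12, of one monomer, flavan-3-ol 10.
2. In the monomer the C3 carbinol is taken back to a ketone (flavan-3-one 9). At this oxidation level ring C can be closed without a C3 stereocentre, and step 5 removes it again with 2,3-cis selectivity.
3. Key disconnection: the C4–C4a bond of ring C. Ketone 9 comes from aryl propargyl ether 8 by gold-catalysed alkyne oxidation; the α-oxo carbene carbon (C4, an enolate carbon of reversed polarity) is attacked by ring A.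
4. Enabling feature: O1 ties C2 to ring A, so C4a (the only free carbon ortho to O1, and para to the C7 oxygen) lies six atoms from the alkyne terminus. The C3 oxygen of the target sits exactly on the internal alkyne carbon.
5. Ring order: rings A and B are bought as arenes; C2 is set by asymmetric propargylic etherification (step 3); ring C is closed once (step 4) and serves both halves; the inter-flavan ether follows.

Key step: step 4

Remark on the chemistry: the (R,R) antipode of the pybox ligand in step 3 is assumed to deliver the S ether; if induction runs the other way, the (S,S) ligand is used and nothing else changes.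

**Step 1**
Reactants: 1 2,3-bis(benzyloxy)benzaldehyde
Product: 3 2,3-bis(benzyloxy)phenol, via aryl formate 2 (not isolated)
Conditions: mCPBA, CH2Cl2, 0 °C to rt; then K2CO3, MeOH, rt
Reagents that add atoms: mCPBA (3-chloroperoxybenzoic acid), OOC(=O)c1cccc(Cl)c1
Why: Baeyer–Villiger (Dakin-type) oxidation, in which the electron-rich ortho-alkoxyaryl group migrates in preference to hydride, followed by mild methanolysis of the formate that leaves the benzyl ethers alone.

**Step 2**
Reactants: 4 4-(benzyloxy)benzaldehyde; 5 ethynylmagnesium bromide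
Product: 7 rac-1-[4-(benzyloxy)phenyl]prop-2-yn-1-yl acetate, via magnesium alkoxide 6 (not isolated)
Conditions: THF, 0 °C; then Ac2O, 0 °C to rt
Reagents that add atoms: acetic anhydride, CC(=O)OC(C)=O
Why: Grignard addition of the acetylide to the aldehyde and acylation of the magnesium alkoxide in the same flask should give the racemic acetate, whose configuration does not matter because step 3 is stereoconvergent.

**Step 3**
Reactants: 7 rac-1-[4-(benzyloxy)phenyl]prop-2-yn-1-yl acetate; 3 2,3-bis(benzyloxy)phenol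
Product: 8 (S)-1,2-bis(benzyloxy)-3-({1-[4-(benzyloxy)phenyl]prop-2-yn-1-yl}oxy)benzene
Conditions: CuOTf·0.5C6H6 (5 mol%), (R,R)-Ph-pybox (2,6-bis[(4R)-4-phenyl-4,5-dihydrooxazol-2-yl]pyridine, 10 mol%), i-Pr2NEt, CH2Cl2, −20 °C
Reagents that add atoms: none
Why: Copper-catalysed asymmetric propargylic substitution: the terminal alkyne forms a copper acetylide, loss of acetate gives a planar copper allenylidene through which both enantiomers of 7 converge, and the pybox ligand directs the phenol to one face of the γ-carbon, setting the future C2 as S.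

**Step 4**
Reactants: 8 (S)-1,2-bis(benzyloxy)-3-({1-[4-(benzyloxy)phenyl]prop-2-yn-1-yl}oxy)benzene
Product: 9 (2R)-7,8-bis(benzyloxy)-2-[4-(benzyloxy)phenyl]chroman-3-one
Conditions: (Me4tBuXPhos)AuCl (5 mol%), AgNTf2 (5 mol%), 2,6-dichloropyridine N-oxide (1.3 equiv), ClCH2CH2Cl, rt (Me4tBuXPhos = di-tert-butyl(2',4',6'-triisopropyl-3,4,5,6-tetramethylbiphenyl-2-yl)phosphine)
Reagents that add atoms: 2,6-dichloropyridine N-oxide, [O-][n+]1c(Cl)cccc1Cl
Why: The cationic monovalent gold catalyst binds the terminal alkyne of 8, the N-oxide oxygen adds to the internal carbon (the future C3), and loss of 2,6-dichloropyridine leaves an α-oxo gold carbene at the terminal carbon (the future C4), an enolate carbon of reversed polarity that can bond to the nucleophilic arene carbon C4a. The closest known reaction type is the gold-catalysed oxidation of aryl propargyl ethers to chroman-3-ones. Ring C closes by six-membered attack of C4a on the carbene carbon (6-exo with respect to the Au=C bond, an electrophilic aromatic substitution), followed by rearomatisation and protodeauration. No new stereocentre arises: C2 is not involved and should survive because no base is present, and C3 is deliberately left as a carbonyl so that step 5 can set it inside the ring. The step needs site selectivity on ring A and chemoselectivity for oxidation over direct hydroarylation: C4a is the only unsubstituted carbon ortho to O1 (C8 carries a benzyloxy group) and is para to the C7 oxygen, closure onto ring B would need a five-membered ring at a carbon meta to its oxygen, and the bulky biaryl phosphine with the hindered N-oxide disfavours double oxidation and 6-endo hydroarylation.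

**Step 5**
Reactants: 9 (2R)-7,8-bis(benzyloxy)-2-[4-(benzyloxy)phenyl]chroman-3-one
Product: 10 (2R,3R)-7,8-bis(benzyloxy)-2-[4-(benzyloxy)phenyl]chroman-3-ol (2,3-cis)
Conditions: L-Selectride (LiBH(s-Bu)3), LiBr, THF, −78 °C; then H2O
Reagents that add atoms: none
Why: Substrate-controlled ketone reduction in which the bulky hydride attacks C3 from the face opposite the equatorial C2 aryl group, so the new hydroxyl should be axial and cis to the aryl group (3R), the outcome established for flavan-3-ones.

**Step 6**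
Reactants: 10 (2R,3R)-7,8-bis(benzyloxy)-2-[4-(benzyloxy)phenyl]chroman-3-ol
Product: 11 (2R,3R)-7,8-bis(benzyloxy)-2-[4-(benzyloxy)phenyl]chroman-3-yl acetate
Conditions: Ac2O, pyridine, DMAP (cat.), CH2Cl2, rt
Reagents that add atoms: acetic anhydride, CC(=O)OC(C)=O
Why: DMAP-catalysed acetylation caps the only nucleophilic site of the future upper unit, so that it cannot trap C4 cations in step 8.

**Step 7**
Reactants: 10 (2R,3R)-7,8-bis(benzyloxy)-2-[4-(benzyloxy)phenyl]chroman-3-ol
Product: 12 (2R,3S,4S)-7,8-bis(benzyloxy)-2-[4-(benzyloxy)phenyl]-3-hydroxychroman-4-yl acetate (2,3-cis-3,4-trans)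
Conditions: DDQ (1.5 equiv), AcOH (20 equiv), CH2Cl2, rt
Reagents that add atoms: acetic acid, CC(=O)O
Why: Oxidative benzylic acetoxylation: DDQ abstracts the axial hydride from C4 (para to the C7 benzyloxy group, ortho to O1) and the large excess of acetic acid should trap the cation anti to the axial 3-hydroxyl, setting C4 as the 3,4-trans acetate.

**Step 8**
Reactants: 11 (2R,3R)-7,8-bis(benzyloxy)-2-[4-(benzyloxy)phenyl]chroman-3-yl acetate; 12 (2R,3S,4S)-7,8-bis(benzyloxy)-2-[4-(benzyloxy)phenyl]-3-hydroxychroman-4-yl acetate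
Product: 13 (2R,3R,4S)-4-{[(2R,3S,4S)-4-acetoxy-7,8-bis(benzyloxy)-2-[4-(benzyloxy)phenyl]chroman-3-yl]oxy}-7,8-bis(benzyloxy)-2-[4-(benzyloxy)phenyl]chroman-3-yl acetate
Conditions: DDQ (1.2 equiv), 4 Å molecular sieves, CH2Cl2, 0 °C to rt (12 in twofold excess, surplus recovered)
Reagents that add atoms: none
Why: DDQ-mediated oxidative C4 etherification of a flavan: only 11 has an axial C4–H aligned with ring A for hydride abstraction (in 12 and in the product the remaining C4–H is equatorial), and the hydroxyl of 12 should add to the cation anti to the axial 3-acetoxy group, setting the upper C4 as the 3,4-trans (4S) ether.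

**Step 9**
Reactants: 13 the diacetate of step 8
Product: 14 (2R,3R,4S)-7,8-bis(benzyloxy)-2-[4-(benzyloxy)phenyl]-4-{[(2R,3R,4S)-7,8-bis(benzyloxy)-2-[4-(benzyloxy)phenyl]-4-hydroxychroman-3-yl]oxy}chroman-3-ol
Conditions: K2CO3, MeOH/THF, 40 °C
Reagents that add atoms: none

Why: Base-catalysed transesterification removes both secondary acetates by acyl–oxygen cleavage, which cannot disturb the benzylic C–O bonds or any stereocentre.

**Step 10**
Reactants: 14 the hexabenzyl ether diol of step 9
Product: 15 (2R,3R,4S)-2-(4-hydroxyphenyl)-4-{[(2R,3R,4S)-4,7,8-trihydroxy-2-(4-hydroxyphenyl)chroman-3-yl]oxy}chromane-3,7,8-triol (CNP0266687.1)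
Conditions: H2 (1 atm), Pd(OH)2/C, THF/MeOH, rt, stopped at the end of hydrogen uptake
Reagents that add atoms: none
Why: Catalytic hydrogenolysis, in which the six aryl benzyl ethers should cleave much faster in neutral medium than the hindered secondary benzylic C4–O bonds of the two flavan units.

**Compound list**

1 | 2,3-bis(benzyloxy)benzaldehyde | O=Cc1cccc(OCc2ccccc2)c1OCc1ccccc1 | starting material
2 | 2,3-bis(benzyloxy)phenyl formate | O=COc1cccc(OCc2ccccc2)c1OCc1ccccc1 | intermediate (not isolated)
3 | 2,3-bis(benzyloxy)phenol | Oc1cccc(OCc2ccccc2)c1OCc1ccccc1 | intermediate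
4 | 4-(benzyloxy)benzaldehyde | O=Cc1ccc(OCc2ccccc2)cc1 | starting material
5 | ethynylmagnesium bromide | C#C[Mg]Br | starting material
6 | bromomagnesium alkoxide of rac-1-[4-(benzyloxy)phenyl]prop-2-yn-1-ol | C#CC(O[Mg]Br)c1ccc(OCc2ccccc2)cc1 | intermediate (not isolated)
7 | rac-1-[4-(benzyloxy)phenyl]prop-2-yn-1-yl acetate | CC(=O)OC(C#C)c1ccc(OCc2ccccc2)cc1 | intermediate
8 | (S)-1,2-bis(benzyloxy)-3-({1-[4-(benzyloxy)phenyl]prop-2-yn-1-yl}oxy)benzene | c1ccccc1COc1ccc([C@H](C#C)Oc2cccc(OCc3ccccc3)c2OCc2ccccc2)cc1 | intermediate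
9 | (2R)-7,8-bis(benzyloxy)-2-[4-(benzyloxy)phenyl]chroman-3-one | c1ccccc1COc1ccc([C@H]2Oc3c(ccc(OCc4ccccc4)c3OCc3ccccc3)CC2=O)cc1 | intermediate
10 | (2R,3R)-7,8-bis(benzyloxy)-2-[4-(benzyloxy)phenyl]chroman-3-ol (2,3-cis) | c1ccccc1COc1ccc([C@H]2Oc3c(ccc(OCc4ccccc4)c3OCc3ccccc3)C[C@H]2O)cc1 | intermediate
11 | (2R,3R)-7,8-bis(benzyloxy)-2-[4-(benzyloxy)phenyl]chroman-3-yl acetate | c1ccccc1COc1ccc([C@H]2Oc3c(ccc(OCc4ccccc4)c3OCc3ccccc3)C[C@H]2OC(C)=O)cc1 | intermediate
12 | (2R,3S,4S)-7,8-bis(benzyloxy)-2-[4-(benzyloxy)phenyl]-3-hydroxychroman-4-yl acetate (2,3-cis-3,4-trans) | c1ccccc1COc1ccc([C@H]2Oc3c(ccc(OCc4ccccc4)c3OCc3ccccc3)[C@H](OC(C)=O)[C@H]2O)cc1 | intermediate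
13 | (2R,3R,4S)-4-{[(2R,3S,4S)-4-acetoxy-7,8-bis(benzyloxy)-2-[4-(benzyloxy)phenyl]chroman-3-yl]oxy}-7,8-bis(benzyloxy)-2-[4-(benzyloxy)phenyl]chroman-3-yl acetate | c1ccccc1COc1ccc([C@H]2Oc3c(ccc(OCc4ccccc4)c3OCc3ccccc3)[C@H](O[C@H]3[C@@H](c4ccc(OCc5ccccc5)cc4)Oc4c(ccc(OCc5ccccc5)c4OCc4ccccc4)[C@@H]3OC(C)=O)[C@H]2OC(C)=O)cc1 | intermediate
14 | (2R,3R,4S)-7,8-bis(benzyloxy)-2-[4-(benzyloxy)phenyl]-4-{[(2R,3R,4S)-7,8-bis(benzyloxy)-2-[4-(benzyloxy)phenyl]-4-hydroxychroman-3-yl]oxy}chroman-3-ol | c1ccccc1COc1ccc([C@H]2Oc3c(ccc(OCc4ccccc4)c3OCc3ccccc3)[C@H](O[C@H]3[C@@H](c4ccc(OCc5ccccc5)cc4)Oc4c(ccc(OCc5ccccc5)c4OCc4ccccc4)[C@@H]3O)[C@H]2O)cc1 | intermediate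
15 | (2R,3R,4S)-2-(4-hydroxyphenyl)-4-{[(2R,3R,4S)-4,7,8-trihydroxy-2-(4-hydroxyphenyl)chroman-3-yl]oxy}chromane-3,7,8-triol | Oc1ccc([C@H]2Oc3c(ccc(O)c3O)[C@H](O[C@H]3[C@@H](c4ccc(O)cc4)Oc4c(ccc(O)c4O)[C@@H]3O)[C@H]2O)cc1 | target

**Totals**

Total step count: 10. Longest linear sequence: 8 steps (steps 2, 3, 4, 5, 6, 8, 9, 10).

**Steps most likely to fail**

Step 8. The hindered axial hydroxyl of 12 may capture the C4 cation too slowly, so that adventitious water or the reduced quinone intercepts it; hydride abstraction at C2 or over-oxidation may also compete. The fallback separates oxidation from coupling and uses soft, thiophilic activation; it sets out from 11 and comes back at 13. Acetoxylation of 11 under the conditions of step 7 (DDQ, AcOH) should give the 3,4-trans diacetate (2R,3S,4S)-7,8-bis(benzyloxy)-2-[4-(benzyloxy)phenyl]chromane-3,4-diyl diacetate F1. BF3·OEt2 and 4-methylbenzenethiol in CH2Cl2 at −78 °C then exchange the C4 acetate for sulfur to give the thioether (2R,3S,4S)-7,8-bis(benzyloxy)-2-[4-(benzyloxy)phenyl]-4-[(4-methylphenyl)sulfanyl]chroman-3-yl acetate F2. AgBF4 in THF at −40 °C ionises only the C–S bond in the presence of 12, whose acetate does not respond to the soft activator, and the hydroxyl of 12 should add anti to the 3-acetoxy group to give 13.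

Step 4. Direct 6-endo hydroarylation of the electron-rich aryl ether may outrun alkyne oxidation, the carbene may be oxidised a second time, or C2 may lose configuration by enolisation of the product. The fallback accepts the hydroarylation and adds the C3 oxygen afterwards; it sets out from 8 and comes back at 9. PtCl2 in toluene at 80 °C without oxidant should close ring C through the same C4–C4a bond to give (2S)-7,8-bis(benzyloxy)-2-[4-(benzyloxy)phenyl]-2H-chromene F3. Hydroboration–oxidation (BH3·THF; then NaOH, H2O2) anti to the aryl group gives (2R,3S)-7,8-bis(benzyloxy)-2-[4-(benzyloxy)phenyl]chroman-3-ol F4 (2,3-trans), and Dess–Martin periodinane oxidises it to ketone 9.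

Step 3. Background ionisation of the cation-stabilised propargylic acetate may open a racemic pathway, and the ortho-substituted phenol may react sluggishly with the copper allenylidene. The fallback sets the stereocentre on the alcohol and forms the ether with inversion; it sets out from 4 and comes back at 8. Me2Zn/ProPhenol-catalysed addition of trimethylsilylacetylene to 4 (ligand antipode chosen for this enantiomer) should give (S)-1-[4-(benzyloxy)phenyl]-3-(trimethylsilyl)prop-2-yn-1-ol F5. K2CO3 in MeOH removes the silyl group to give (R)-1-[4-(benzyloxy)phenyl]prop-2-yn-1-ol F6, and Mitsunobu etherification with phenol 3 (PPh3, DIAD, toluene, −20 °C) inverts the carbinol carbon to give 8.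

**Further compounds**

F1 | step 8 | (2R,3S,4S)-7,8-bis(benzyloxy)-2-[4-(benzyloxy)phenyl]chromane-3,4-diyl diacetate | c1ccccc1COc1ccc([C@H]2Oc3c(ccc(OCc4ccccc4)c3OCc3ccccc3)[C@H](OC(C)=O)[C@H]2OC(C)=O)cc1
F2 | step 8 | (2R,3S,4S)-7,8-bis(benzyloxy)-2-[4-(benzyloxy)phenyl]-4-[(4-methylphenyl)sulfanyl]chroman-3-yl acetate | c1ccccc1COc1ccc([C@H]2Oc3c(ccc(OCc4ccccc4)c3OCc3ccccc3)[C@H](Sc3ccc(C)cc3)[C@H]2OC(C)=O)cc1
F3 | step 4 | (2S)-7,8-bis(benzyloxy)-2-[4-(benzyloxy)phenyl]-2H-chromene | c1ccccc1COc1ccc([C@H]2Oc3c(ccc(OCc4ccccc4)c3OCc3ccccc3)C=C2)cc1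
F4 | step 4 | (2R,3S)-7,8-bis(benzyloxy)-2-[4-(benzyloxy)phenyl]chroman-3-ol (2,3-trans) | c1ccccc1COc1ccc([C@H]2Oc3c(ccc(OCc4ccccc4)c3OCc3ccccc3)C[C@@H]2O)cc1
F5 | step 3 | (S)-1-[4-(benzyloxy)phenyl]-3-(trimethylsilyl)prop-2-yn-1-ol | c1ccccc1COc1ccc([C@@H](C#C[Si](C)(C)C)O)cc1
F6 | step 3 | (R)-1-[4-(benzyloxy)phenyl]prop-2-yn-1-ol | c1ccccc1COc1ccc([C@@H](C#C)O)cc1
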